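**Assumption:** the bridged hemiketal is the preferred form of the hydroxy aryl ketone, as in the natural product, so the photoproduct is isolated directly as the hemiketal.

## Retrosynthetic overview
1. Komaroviquinone comes from the 12-desmethoxy quinone by conjugate addition of MeOH and reoxidation. That quinone comes from its 11,14-dimethoxyarene by oxidative demethylation, which is the dearomatization to the quinone.
2. The 8-oxabicyclo[3.2.1] hemiketal (C10 quaternary ether carbon, C7 hemiketal, C20 methylene) is made in one step. An aryl ketone with an ortho-methyl group (thymol-type arene) undergoes photoenolization, which breaks the arene's aromaticity to give a hydroxy-o-quinodimethane. This adds across the C10 ketone of the cyclohexanone in an intramolecular oxa-Diels–Alder reaction.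
3. The 1,4-diketone comes from an aryllithium adding to a cis-fused γ-lactone, then oxidation of the resulting secondary alcohol.
4. The lactone comes from a cyclohexenylacetic acid. That acid comes from a Johnson–Claisen rearrangement of an enantioenriched 4,4-dimethylcyclohexenol, which transfers the carbinol chirality to C5.
5. Rings are formed in the order A (cyclohexenone), then C (arene from thymoquinone), then the B ring and oxa-bridge in the photochemical step.

## Route

**Step 1**
- Reactants: 1 thymoquinone
- Product: 2 2-isopropyl-1,4-dimethoxy-5-methylbenzene
- Conditions: Na2S2O4, Bu4NBr, THF/H2O, rt; then Me2SO4, KOH (aq), rt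
- Reagents that add atoms: dimethyl sulfate, COS(=O)(=O)OC (adds two CH3)
- Why: Dithionite reduces the quinone to the hydroquinone, which is O-methylated (reductive methylation). This gives a hydroquinone dimethyl ether that can survive the later organolithium and photochemical steps. No stereocenters are involved.

**Step 2**
- Reactants: 2
- Product: 3 1-bromo-2,5-dimethoxy-3-isopropyl-6-methylbenzene
- Conditions: NBS, MeCN, 0 °C → rt, dark
- Reagents that add atoms: NBS, O=C1CCC(=O)N1Br (adds Br)
- Why: Electrophilic aromatic bromination (no radical initiator) goes to the ring CH flanked by methyl rather than isopropyl. This position becomes C8, the future attachment point of C7.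

**Step 3**
- Reactants: 4 4,4-dimethylcyclohex-2-en-1-one
- Product: 5 (R)-4,4-dimethylcyclohex-2-en-1-ol
- Conditions: (S)-Me-CBS (10 mol%), BH3·SMe2, THF, –20 °C
- Reagents that add atoms: none
- Why: Corey–Bakshi–Shibata reduction discriminates the enantiotopic faces of the prochiral enone. The (S)-catalyst is chosen to give the (R)-alcohol, and the ee is to be confirmed by Mosher analysis or HPLC. This carbinol configuration sets C5 in the next step.

**Step 4**
- Reactants: 5
- Product: 6 ethyl 2-[(1R)-6,6-dimethylcyclohex-2-en-1-yl]acetate
- Conditions: CH3C(OEt)3 (excess), EtCO2H (cat.), 140 °C, sealed tube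
- Reagents that add atoms: triethyl orthoacetate, CCOC(C)(OCC)OCC (adds the CH2CO2Et unit)
- Why: Johnson–Claisen [3,3] rearrangement is suprafacial, so the new C5–C6 bond forms on the face that carried the C–O bond. This creates the C5 stereocenter (S in the target numbering; R by CIP in this intermediate). The alkene moves to C10=C1.

**Step 5**
- Reactants: 6
- Product: 7 (R)-2-(6,6-dimethylcyclohex-2-en-1-yl)acetic acid
- Conditions: LiOH, THF/MeOH/H2O, rt; then 1 M HCl
- Reagents that add atoms: water, O (gives the acid OH)
- Why: Ester saponification. The alkene and C5 are untouched, and C5 is not enolizable because it is β to the carbonyl.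

**Step 6**
- Reactants: 7
- Product: 8 (3aS,7aR)-4,4-dimethylhexahydrobenzofuran-2(3H)-one (cis-fused lactone)
- Conditions: TfOH (5 mol%), 1,2-dichloroethane, 60 °C
- Reagents that add atoms: none
- Why: Brønsted-acid hydroacyloxylation of the alkene closes a γ-lactone 5-exo at C10, which is forced to be cis-fused. C10 configuration is irrelevant because C10 is oxidized to a ketone two steps later.

**Step 7**
- Reactants: 3 and 8
- Product: 9 1-(2,5-dimethoxy-3-isopropyl-6-methylphenyl)-2-[(1S,2R)-2-hydroxy-6,6-dimethylcyclohexyl]ethan-1-one (open form of the lactol)
- Conditions: 3, n-BuLi (1.05 equiv), THF, –78 °C, 20 min; then 8, –78 → 0 °C; aq NH4Cl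
- Reagents that add atoms: none (n-BuLi and NH4Cl leave only H)
- Why: Br/Li exchange gives a hindered aryllithium that adds once to the lactone carbonyl, as in Weinreb-type ketone synthesis. The stable lactol alkoxide prevents double addition and is the ring–chain tautomer of the hydroxy ketone. C5 is untouched.

**Step 8**
- Reactants: 9
- Product: 10 (S)-2-[2-(2,5-dimethoxy-3-isopropyl-6-methylphenyl)-2-oxoethyl]-3,3-dimethylcyclohexan-1-one
- Conditions: Dess–Martin periodinane, NaHCO3, CH2Cl2, 0 °C → rt
- Reagents that add atoms: none
- Why: Oxidation of the secondary alcohol in the ring–chain mixture to the ketone gives the 1,4-diketone. Buffering prevents epimerization at C5, which is α to the new ketone.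

**Step 9**
- Reactants: 10
- Product: 11 hemiketal 8-oxabicyclo[3.2.1] core, 11,14-dimethoxy, 12-H
- Conditions: hν (350 nm), degassed benzene (5 mM), 25 °C
- Reagents that add atoms: none (isomerization)
- Why: **Proposed new method:** The excited aryl ketone abstracts a hydrogen from the ortho-methyl group (1,5-H shift) to give the (E)-hydroxy-o-quinodimethane, which is a dearomatized arene. The tethered cyclohexanone C=O acts as the heterodienophile in an oxa-Diels–Alder reaction. C20 bonds to C10 and the carbonyl O bonds to C7, re-aromatizing the ring and leaving the enol OH on C7 as the hemiketal OH. This is a bridged-mode cycloaddition with a two-atom tether. Only the cis O/C6 bridge is geometrically possible, so C10 and C7 follow from C5. The closest known chemistry is photoenolization/Diels–Alder and o-quinodimethane/carbonyl hetero-Diels–Alder.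

**Step 10**
- Reactants: 11
- Product: 12 12-desmethoxy-komaroviquinone (quinone)
- Conditions: CAN (4 equiv), MeCN/H2O 3:1, 0 °C, 10 min
- Reagents that add atoms: water, O (the quinone oxygens come from water, with loss of MeOH)
- Why: Oxidative demethylation of a 1,4-dimethoxyarene to the p-quinone. The bridged hemiketal and tertiary ether are not oxidizable, and no stereocenter is changed.

**Step 11**
- Reactants: 12
- Product: 13 komaroviquinone
- Conditions: CeCl3·7H2O (20 mol%), MeOH, rt; then Ag2O, CH2Cl2, rt
- Reagents that add atoms: methanol, CO (adds OMe)
- Why: Lewis-acid-catalysed oxa-Michael addition of MeOH to the only quinone C–H (C12, β to the C14 carbonyl), followed by reoxidation of the methoxyhydroquinone, gives the vinylogous ester. The site is unambiguous, and no stereocenters are touched.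

## Compound list
1 | thymoquinone | CC1=CC(=O)C(C(C)C)=CC1=O | starting material
2 | 2-isopropyl-1,4-dimethoxy-5-methylbenzene | Cc1cc(OC)c(C(C)C)cc1OC | intermediate
3 | 1-bromo-2,5-dimethoxy-3-isopropyl-6-methylbenzene | COc1cc(C(C)C)c(OC)c(Br)c1C | intermediate
4 | 4,4-dimethylcyclohex-2-en-1-one | CC1(C)CCC(=O)C=C1 | starting material
5 | (R)-4,4-dimethylcyclohex-2-en-1-ol | O[C@H]1C=CC(C)(C)CC1 | intermediate
6 | ethyl 2-[(1R)-6,6-dimethylcyclohex-2-en-1-yl]acetate | CCOC(=O)C[C@@H]1C=CCCC1(C)C | intermediate
7 | (R)-2-(6,6-dimethylcyclohex-2-en-1-yl)acetic acid | OC(=O)C[C@@H]1C=CCCC1(C)C | intermediate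
8 | (3aS,7aR)-4,4-dimethylhexahydrobenzofuran-2(3H)-one | O=C1C[C@H]2C(C)(C)CCC[C@H]2O1 | intermediate
9 | aryl ketone / cis-2-hydroxycyclohexyl (open form of the lactol) | COc1cc(C(C)C)c(OC)c(C(=O)C[C@H]2C(C)(C)CCC[C@H]2O)c1C | intermediate
10 | 1,4-diketone | COc1cc(C(C)C)c(OC)c(C(=O)C[C@H]2C(C)(C)CCCC2=O)c1C | intermediate
11 | bridged hemiketal dimethoxyarene | COc1cc(C(C)C)c(OC)c2c1C[C@@]34CCCC(C)(C)[C@@H]3C[C@]2(O)O4 | intermediate
12 | 12-desmethoxy-komaroviquinone | C1=C(C(C)C)C(=O)C2=C(C[C@@]34CCCC(C)(C)[C@@H]3C[C@]2(O)O4)C1=O | intermediate
13 | komaroviquinone | COC1=C(C(C)C)C(=O)C2=C(C[C@@]34CCCC(C)(C)[C@@H]3C[C@]2(O)O4)C1=O | target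

## Totals
- **Total steps:** 11 (arene branch 2 steps; A-ring branch 4 steps; coupling and endgame 5 steps).
- **Longest linear sequence:** 9 steps (Steps 3–11).

## Three steps most likely to fail
1. **Step 9 (photoenol oxa-Diels–Alder).** Norrish II γ-H abstraction at C5–H or reversion of the photoenol could compete with bridged-mode cycloaddition.
   - Fallback (changes the approach): form the C20–C9 bond first. Negishi-couple a benzylzinc reagent from the arene to 2-iodo-4,4-dimethylcyclohexenone. Then run the CBS, Claisen and hydroacyloxylation sequence to a 10-(arylmethyl) lactone. Close the B ring by Br/Li addition to the lactone carbonyl, which gives the hemiketal directly.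
2. **Step 7 (hindered aryllithium plus lactone).** Enolization of the lactone or low conversion is possible.
   - Fallback: make the Weinreb amide of 7 and add the aryllithium to give the unsaturated aryl ketone. Then install the C10 ketone by Wacker oxidation, avoiding the lactone.
3. **Step 11 (late C12 methoxylation of a hindered quinone).** Conversion or hydroquinone reoxidation may be poor.
   - Fallback: swap which substituent is installed last. Start from 2-methoxy-6-methylphenol and carry the C12 OMe through Fremy oxidation, reductive methylation and bromination. Run the same sequence, then install the isopropyl group on the final quinone by Ag(I)/persulfate radical alkylation with isobutyric acid.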